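The route cuts C3–C4 and C5–C10 together. The feature exploited is the tetrasubstituted C4=C5 alkene: it carries the C15 methyl, lies at the fusion of ring A and ring B and flanks the quaternary C10, so it is read as a methyl alkyne (C15–C4≡C5) that has added across a C10=C1–C2=C3 diene. One nickel-catalysed intramolecular [4+2] cycloaddition should therefore close both rings, form two C–C bonds and set C10, steered by a silyl ether at C8. Its precursor is an acyclic (E)-dienyne: a methyl alkyne and a methyl-substituted 1,3-diene joined by a four-carbon tether (C6–C9) bearing an (R)-configured C8 silyloxy group.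

Key step: step 6

Conventions: bicyclic compounds carry eudesmane locants ("11,12,13-trinoreudesmane" is the 4,10-dimethyldecalin core without C11–C13); β is the face of the C10 methyl; the C10 descriptor changes from S to R between 12 and 13 only through CIP priorities.

Assumption: the chiral phosphoric acid is taken to show the same facial preference with this aliphatic aldehyde as with aryl aldehydes (the (R)-acid sending the nucleophile to the Re face), so the (S)-acid is specified for the (4R)-alcohol; the antipodal acid is used if the first run shows the opposite sense.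

Step 1
Reactants: 1 hex-4-yn-1-ol
Product: 2 hex-4-ynal
Conditions: TEMPO (10 mol%), PhI(OAc)2, CH2Cl2, rt
Reagents that add atoms: none
Why: Oxoammonium (TEMPO) oxidation with PhI(OAc)2 as terminal oxidant should stop at the aldehyde and leave the internal alkyne untouched, the volatile aldehyde being purified by short-path distillation.

Step 2
Reactants: 2 hex-4-ynal; 3 allenylboronic acid pinacol ester
Product: 4 (4R)-nona-1,7-diyn-4-ol
Conditions: (S)-TRIP phosphoric acid (10 mol%), 4 Å MS, cyclohexane, 0 °C → rt; aqueous work-up
Reagents that add atoms: allenylboronic acid pinacol ester 3, C=C=CB1OC(C)(C)C(C)(C)O1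
Why: Chiral phosphoric acid-catalysed asymmetric propargylation with an allenylboronate passes through a closed six-membered SE2' transition state in which the acid activates the boronate and shields one aldehyde face, so Si-face attack should set the (4R)-carbinol and γ-transfer should give the homopropargylic alcohol.

Step 3
Reactants: 4 (4R)-nona-1,7-diyn-4-ol
Product: 5 tert-butyl(dimethyl){[(4R)-nona-1,7-diyn-4-yl]oxy}silane
Conditions: t-BuMe2SiCl, imidazole, DMF, rt
Reagents that add atoms: tert-butyldimethylsilyl chloride, CC(C)(C)[Si](C)(C)Cl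
Why: Imidazole-promoted silylation of a secondary alcohol is routine, and the silyl ether should survive the organoaluminium, palladium, nickel, peroxide and hydride steps ahead while serving as the one substituent that steers the cycloaddition.

Step 4
Reactants: 5 tert-butyl(dimethyl){[(4R)-nona-1,7-diyn-4-yl]oxy}silane; 6 trimethylaluminium
Product: 8 tert-butyl{[(1E,4R)-1-iodo-2-methylnon-1-en-7-yn-4-yl]oxy}dimethylsilane, via alkenyldimethylalane 7 (not isolated)
Conditions: AlMe3 (2.5 equiv), Cp2ZrCl2 (20 mol%), CH2Cl2, 0 °C → rt; then I2, THF, −30 °C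
Reagents that add atoms: trimethylaluminium 6, C[Al](C)C; iodine, II
Why: Zirconium-catalysed syn-methylalumination (Negishi carboalumination) should take the terminal alkyne much faster than the dialkyl-substituted alkyne and place methyl on the internal carbon, and iodinolysis with retention should give the (E)-iodide that fixes the diene geometry.

Step 5
Reactants: 8 tert-butyl{[(1E,4R)-1-iodo-2-methylnon-1-en-7-yn-4-yl]oxy}dimethylsilane; 9 vinylboronic acid pinacol ester
Product: 10 tert-butyl(dimethyl){[(3E,6R)-4-methylundeca-1,3-dien-9-yn-6-yl]oxy}silane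
Conditions: Pd(PPh3)4 (5 mol%), K3PO4, THF/H2O, 50 °C
Reagents that add atoms: vinylboronic acid pinacol ester 9, C=CB1OC(C)(C)C(C)(C)O1
Why: Suzuki–Miyaura coupling of an alkenyl iodide with a vinylboronate proceeds with retention of the (E)-geometry under mild aqueous phosphate conditions that should leave the silyl ether and the internal alkyne untouched.

Step 6
Reactants: 10 tert-butyl(dimethyl){[(3E,6R)-4-methylundeca-1,3-dien-9-yn-6-yl]oxy}silane
Product: 11 (8R,10S)-8α-(tert-butyldimethylsilyloxy)-11,12,13-trinoreudesma-1,4-diene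
Conditions: Ni(cod)2 (10 mol%), P[OCH(CF3)2]3 (30 mol%), cyclohexane (0.01 M), 80 °C
Reagents that add atoms: none
Why: Zerovalent nickel carrying an electron-poor phosphite should bind the methyl alkyne and the C10=C1 alkene and couple them oxidatively to a nickelacyclopentene (C5–C10 formed), which slips through its η3-allyl form to a seven-membered nickelacycle and forms C3–C4 by reductive elimination, returning the catalyst. The closest known reaction type is the nickel- or rhodium-catalysed intramolecular [4+2] cycloaddition of unactivated dienynes to bicyclic cyclohexa-1,4-dienes. Ring B closes over the four-carbon tether (C6–C9) through the C5–C10 bond in the oxidative cyclisation, and ring A closes through the C3–C4 bond in the reductive elimination, leaving C4=C5 and C1=C2. The only new stereocentre, C10, is controlled by the C8 silyl ether: C1 must stay near the plane of the alkyne, so the C10 methyl is axial on the nascent chair-like ring B, and the silyloxy group takes the equatorial site to avoid a 1,3-diaxial clash with it, which should give the 8α-oxygen/10β-methyl (trans) isomer. The step needs this facial selectivity and needs the intramolecular path to outrun diene oligomerisation; the first is secured by the single C8 substituent on a short tether, the second by high dilution and by the (E)-geometry that keeps the tether on the outer diene position.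

Step 7
Reactants: 11 (8R,10S)-8α-(tert-butyldimethylsilyloxy)-11,12,13-trinoreudesma-1,4-diene
Product: 12 (8R,10S)-8α-(tert-butyldimethylsilyloxy)-11,12,13-trinoreudesma-1,4-dien-3-one
Conditions: Rh2(cap)4 (1 mol%), t-BuOOH (5 equiv), K2CO3 (0.5 equiv), CH2Cl2, rt
Reagents that add atoms: tert-butyl hydroperoxide, CC(C)(C)OO
Why: Dirhodium caprolactamate/hydroperoxide allylic oxidation abstracts the weakest C–H bond, the doubly allylic C3–H, and the C3 peroxide collapses to the cross-conjugated dienone, aromatisation being impossible because C10 is quaternary and a limited oxidant charge guarding against further oxidation at C6.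

Step 8
Reactants: 12 (8R,10S)-8α-(tert-butyldimethylsilyloxy)-11,12,13-trinoreudesma-1,4-dien-3-one
Product: 13 (8R,10R)-8α-(tert-butyldimethylsilyloxy)-11,12,13-trinoreudesm-4-en-3-one
Conditions: H2 (1 atm), RhCl(PPh3)3 (10 mol%), benzene/EtOH, rt
Reagents that add atoms: none
Why: Homogeneous hydrogenation with RhCl(PPh3)3 is very sensitive to alkene substitution and should saturate only the disubstituted C1=C2 bond of the 1,4-dien-3-one, leaving the tetrasubstituted C4=C5 bond.

Step 9
Reactants: 13 (8R,10R)-8α-(tert-butyldimethylsilyloxy)-11,12,13-trinoreudesm-4-en-3-one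
Product: 14 (3S,8R,10R)-8α-(tert-butyldimethylsilyloxy)-11,12,13-trinoreudesm-4-en-3β-ol
Conditions: NaBH4, CeCl3·7H2O, MeOH, −78 → −40 °C
Reagents that add atoms: none
Why: Luche reduction gives clean 1,2-reduction, and hydride should add axially to C3 from the α face of the ring A half-chair, as with steroidal 4-en-3-ones, so that the new hydroxyl is pseudo-equatorial and β.

Step 10
Reactants: 14 (3S,8R,10R)-8α-(tert-butyldimethylsilyloxy)-11,12,13-trinoreudesm-4-en-3β-ol; 15 2-methylpropanoic anhydride
Product: 16 (3S,8R,10R)-8α-(tert-butyldimethylsilyloxy)-11,12,13-trinoreudesm-4-en-3β-yl 2-methylpropanoate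
Conditions: (i-PrCO)2O, Et3N, DMAP (cat.), CH2Cl2, 0 °C → rt
Reagents that add atoms: 2-methylpropanoic anhydride 15, CC(C)C(=O)OC(=O)C(C)C
Why: DMAP-catalysed acylation of the only free hydroxyl installs the final C3 ester early, where it also protects the allylic alcohol.

Step 11
Reactants: 16 (3S,8R,10R)-8α-(tert-butyldimethylsilyloxy)-11,12,13-trinoreudesm-4-en-3β-yl 2-methylpropanoate
Product: 17 (3S,8R,10R)-8α-hydroxy-11,12,13-trinoreudesm-4-en-3β-yl 2-methylpropanoate
Conditions: HF·pyridine, THF/pyridine, 0 °C → rt
Reagents that add atoms: none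
Why: Fluoride cleavage of the Si–O bond under buffered conditions should remove the silyl ether without acyl migration or loss of the hindered allylic ester.

Step 12
Reactants: 17 (3S,8R,10R)-8α-hydroxy-11,12,13-trinoreudesm-4-en-3β-yl 2-methylpropanoate
Product: 18 (3S,10R)-8-oxo-11,12,13-trinoreudesm-4-en-3β-yl 2-methylpropanoate
Conditions: Dess–Martin periodinane, NaHCO3, CH2Cl2, 0 °C → rt
Reagents that add atoms: none
Why: Dess–Martin oxidation under buffered neutral conditions should give the C8 ketone without touching the non-conjugated C4=C5 alkene or the ester, erasing the C8 stereocentre once it has done its work.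

Step 13
Reactants: 18 (3S,10R)-8-oxo-11,12,13-trinoreudesm-4-en-3β-yl 2-methylpropanoate; 19 allyl bromide
Product: 22 (3S,7S,10R)-7β-allyl-8-oxo-11,12,13-trinoreudesm-4-en-3β-yl 2-methylpropanoate, via lithium enolate 20 (not isolated), via 7α-allyl epimer 21 (not isolated)
Conditions: LiN(i-Pr)2 (1.05 equiv), THF, −78 °C; allyl bromide, −78 → −20 °C; crude product, then KOt-Bu (0.2 equiv), t-BuOH/THF, 0 °C
Reagents that add atoms: allyl bromide 19, C=CCBr
Why: The lithium amide should remove a C7 proton (the α-methylene remote from the quaternary C10 and far more acidic than the hindered ester α-CH), SN2 allylation of the enolate follows, and catalytic tert-butoxide then equilibrates C7 through the enolate toward the equatorial 7β-allyl ketone, the residual epimer being separated and resubjected.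

Step 14
Reactants: 22 (3S,7S,10R)-7β-allyl-8-oxo-11,12,13-trinoreudesm-4-en-3β-yl 2-methylpropanoate
Product: 23 (3S,7S,8R,10R)-7β-allyl-8β-hydroxy-11,12,13-trinoreudesm-4-en-3β-yl 2-methylpropanoate
Conditions: Li[HB(s-Bu)3] (1.2 equiv), THF, −78 °C
Reagents that add atoms: none
Why: The bulky trialkylborohydride should attack C8 along the equatorial α trajectory, the axial β approach being blocked by the 1,3-related axial C10 methyl, which gives the axial 8β-alcohol cis to the 7β-allyl group while the ester is not reduced at −78 °C.

Step 15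
Reactants: 23 (3S,7S,8R,10R)-7β-allyl-8β-hydroxy-11,12,13-trinoreudesm-4-en-3β-yl 2-methylpropanoate; 24 acetic anhydride
Product: 25 (3S,7S,8R,10R)-8β-acetoxy-7β-allyl-11,12,13-trinoreudesm-4-en-3β-yl 2-methylpropanoate
Conditions: Ac2O, pyridine, DMAP (cat.), CH2Cl2, rt → 40 °C
Reagents that add atoms: acetic anhydride 24, CC(=O)OC(C)=O
Why: DMAP-catalysed acetylation of the hindered axial alcohol installs the final C8 acetate before any C12 carboxyl exists, so no γ-lactone can form later.

Step 16
Reactants: 25 (3S,7S,8R,10R)-8β-acetoxy-7β-allyl-11,12,13-trinoreudesm-4-en-3β-yl 2-methylpropanoate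
Product: 27 (3S,7R,8R,10R)-8β-acetoxy-3β-(2-methylpropanoyloxy)-13-noreudesm-4-en-12-al, via vicinal diol 26 (not isolated)
Conditions: OsO4 (2 mol%), NaIO4 (4 equiv), 2,6-lutidine, 1,4-dioxane/H2O, rt
Reagents that add atoms: osmium tetroxide, O=[Os](=O)(=O)=O; sodium periodate, [Na+].[O-]I(=O)(=O)=O
Why: In this Lemieux–Johnson cleavage OsO4 should dihydroxylate the unhindered monosubstituted alkene far faster than the shielded tetrasubstituted C4=C5 bond, and periodate cleaves the diol in the same flask to the C12 aldehyde.

Step 17
Reactants: 27 (3S,7R,8R,10R)-8β-acetoxy-3β-(2-methylpropanoyloxy)-13-noreudesm-4-en-12-al; 28 formaldehyde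
Product: 29 (3S,7R,8R,10R)-8β-acetoxy-3β-(2-methylpropanoyloxy)eudesma-4,11(13)-dien-12-al
Conditions: CH2O (37% aq.), pyrrolidine (10 mol%), EtCO2H (10 mol%), i-PrOH, 45 °C
Reagents that add atoms: formaldehyde 28, C=O
Why: Amine/acid-catalysed α-methylenation of an aldehyde (Mannich condensation through the enamine, then β-elimination of the amine) should turn the C11 methylene into the C11=C13 alkene under near-neutral conditions that both esters tolerate.

Step 18
Reactants: 29 (3S,7R,8R,10R)-8β-acetoxy-3β-(2-methylpropanoyloxy)eudesma-4,11(13)-dien-12-al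
Product: 30 (3S,7R,8R,10R)-8β-acetoxy-3β-(2-methylpropanoyloxy)eudesma-4,11(13)-dien-12-oic acid
Conditions: NaClO2, NaH2PO4, 2-methylbut-2-ene, t-BuOH/H2O, 0 °C → rt
Reagents that add atoms: sodium chlorite, [Na+].[O-]Cl=O
Why: Pinnick oxidation should convert the 2-substituted acrolein into the acrylic acid chemoselectively, the hypochlorous acid by-product being scavenged by 2-methylbut-2-ene so that neither alkene is chlorinated and no ester is cleaved.

Step 19
Reactants: 30 (3S,7R,8R,10R)-8β-acetoxy-3β-(2-methylpropanoyloxy)eudesma-4,11(13)-dien-12-oic acid; 31 (trimethylsilyl)diazomethane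
Product: 32 methyl (3S,7R,8R,10R)-8β-acetoxy-3β-(2-methylpropanoyloxy)eudesma-4,11(13)-dien-12-oate
Conditions: Me3SiCHN2, MeOH/toluene, 0 °C
Reagents that add atoms: (trimethylsilyl)diazomethane 31, C[Si](C)(C)C=[N+]=[N-]
Why: Diazoalkane O-methylation of the carboxylic acid in methanol is neutral and should give the methyl ester without touching the acetate, the isobutyrate or the acrylate double bond.

Compound list
1 | hex-4-yn-1-ol | CC#CCCCO | starting material
2 | hex-4-ynal | CC#CCCC=O | intermediate
3 | allenylboronic acid pinacol ester | C=C=CB1OC(C)(C)C(C)(C)O1 | starting material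
4 | (4R)-nona-1,7-diyn-4-ol | CC#CCC[C@@H](O)CC#C | intermediate
5 | tert-butyl(dimethyl){[(4R)-nona-1,7-diyn-4-yl]oxy}silane | CC#CCC[C@@H](O[Si](C)(C)C(C)(C)C)CC#C | intermediate
6 | trimethylaluminium | C[Al](C)C | starting material
7 | dimethyl[(1E,4R)-4-(tert-butyldimethylsilyloxy)-2-methylnon-1-en-7-yn-1-yl]alane (formed in the flask) | CC#CCC[C@@H](O[Si](C)(C)C(C)(C)C)C/C(C)=C/[Al](C)C | intermediate
8 | tert-butyl{[(1E,4R)-1-iodo-2-methylnon-1-en-7-yn-4-yl]oxy}dimethylsilane | CC#CCC[C@@H](O[Si](C)(C)C(C)(C)C)C/C(C)=C/I | intermediate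
9 | vinylboronic acid pinacol ester | C=CB1OC(C)(C)C(C)(C)O1 | starting material
10 | tert-butyl(dimethyl){[(3E,6R)-4-methylundeca-1,3-dien-9-yn-6-yl]oxy}silane | CC#CCC[C@@H](O[Si](C)(C)C(C)(C)C)C/C(C)=C/C=C | intermediate
11 | (8R,10S)-8α-(tert-butyldimethylsilyloxy)-11,12,13-trinoreudesma-1,4-diene | CC(C)(C)[Si](C)(C)O[C@@H]1CCC2=C(C)CC=C[C@]2(C)C1 | intermediate
12 | (8R,10S)-8α-(tert-butyldimethylsilyloxy)-11,12,13-trinoreudesma-1,4-dien-3-one | CC(C)(C)[Si](C)(C)O[C@@H]1CCC2=C(C)C(=O)C=C[C@]2(C)C1 | intermediate
13 | (8R,10R)-8α-(tert-butyldimethylsilyloxy)-11,12,13-trinoreudesm-4-en-3-one | CC(C)(C)[Si](C)(C)O[C@@H]1CCC2=C(C)C(=O)CC[C@]2(C)C1 | intermediate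
14 | (3S,8R,10R)-8α-(tert-butyldimethylsilyloxy)-11,12,13-trinoreudesm-4-en-3β-ol | CC(C)(C)[Si](C)(C)O[C@@H]1CCC2=C(C)[C@@H](O)CC[C@]2(C)C1 | intermediate
15 | 2-methylpropanoic anhydride | CC(C)C(=O)OC(=O)C(C)C | starting material
16 | (3S,8R,10R)-8α-(tert-butyldimethylsilyloxy)-11,12,13-trinoreudesm-4-en-3β-yl 2-methylpropanoate | CC(C)(C)[Si](C)(C)O[C@@H]1CCC2=C(C)[C@@H](OC(=O)C(C)C)CC[C@]2(C)C1 | intermediate
17 | (3S,8R,10R)-8α-hydroxy-11,12,13-trinoreudesm-4-en-3β-yl 2-methylpropanoate | O[C@@H]1CCC2=C(C)[C@@H](OC(=O)C(C)C)CC[C@]2(C)C1 | intermediate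
18 | (3S,10R)-8-oxo-11,12,13-trinoreudesm-4-en-3β-yl 2-methylpropanoate | O=C1CCC2=C(C)[C@@H](OC(=O)C(C)C)CC[C@]2(C)C1 | intermediate
19 | allyl bromide | C=CCBr | starting material
20 | lithium C7=C8 enolate of 18 (formed in the flask) | [Li]OC1=CCC2=C(C)[C@@H](OC(=O)C(C)C)CC[C@]2(C)C1 | intermediate
21 | (3S,7R,10R)-7α-allyl-8-oxo-11,12,13-trinoreudesm-4-en-3β-yl 2-methylpropanoate (formed in the flask) | C=CC[C@@H]1CC2=C(C)[C@@H](OC(=O)C(C)C)CC[C@]2(C)CC1=O | intermediate
22 | (3S,7S,10R)-7β-allyl-8-oxo-11,12,13-trinoreudesm-4-en-3β-yl 2-methylpropanoate | C=CC[C@H]1CC2=C(C)[C@@H](OC(=O)C(C)C)CC[C@]2(C)CC1=O | intermediate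
23 | (3S,7S,8R,10R)-7β-allyl-8β-hydroxy-11,12,13-trinoreudesm-4-en-3β-yl 2-methylpropanoate | C=CC[C@H]1CC2=C(C)[C@@H](OC(=O)C(C)C)CC[C@]2(C)C[C@H]1O | intermediate
24 | acetic anhydride | CC(=O)OC(C)=O | starting material
25 | (3S,7S,8R,10R)-8β-acetoxy-7β-allyl-11,12,13-trinoreudesm-4-en-3β-yl 2-methylpropanoate | C=CC[C@H]1CC2=C(C)[C@@H](OC(=O)C(C)C)CC[C@]2(C)C[C@H]1OC(C)=O | intermediate
26 | (3S,7R,8R,10R)-8β-acetoxy-7β-(2,3-dihydroxypropyl)-11,12,13-trinoreudesm-4-en-3β-yl 2-methylpropanoate (both carbinol epimers, formed in the flask) | OCC(O)C[C@H]1CC2=C(C)[C@@H](OC(=O)C(C)C)CC[C@]2(C)C[C@H]1OC(C)=O | intermediate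
27 | (3S,7R,8R,10R)-8β-acetoxy-3β-(2-methylpropanoyloxy)-13-noreudesm-4-en-12-al | O=CC[C@H]1CC2=C(C)[C@@H](OC(=O)C(C)C)CC[C@]2(C)C[C@H]1OC(C)=O | intermediate
28 | formaldehyde | C=O | starting material
29 | (3S,7R,8R,10R)-8β-acetoxy-3β-(2-methylpropanoyloxy)eudesma-4,11(13)-dien-12-al | C=C(C=O)[C@H]1CC2=C(C)[C@@H](OC(=O)C(C)C)CC[C@]2(C)C[C@H]1OC(C)=O | intermediate
30 | (3S,7R,8R,10R)-8β-acetoxy-3β-(2-methylpropanoyloxy)eudesma-4,11(13)-dien-12-oic acid | C=C(C(=O)O)[C@H]1CC2=C(C)[C@@H](OC(=O)C(C)C)CC[C@]2(C)C[C@H]1OC(C)=O | intermediate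
31 | (trimethylsilyl)diazomethane | C[Si](C)(C)C=[N+]=[N-] | starting material
32 | methyl (3S,7R,8R,10R)-8β-acetoxy-3β-(2-methylpropanoyloxy)eudesma-4,11(13)-dien-12-oate | C=C(C(=O)OC)[C@H]1CC2=C(C)[C@@H](OC(=O)C(C)C)CC[C@]2(C)C[C@H]1OC(C)=O | target

Total step count: 19
Longest linear sequence: 19 steps (1 to 32)

Steps most likely to fail

Step 6. The oxidative cyclisation may stall at the methyl-bearing, inward-substituted diene terminus, so that diene oligomerisation or alkyne trimerisation consumes the substrate, and facial control by the remote C8 ether may be incomplete. The fallback sets out from 10 and comes back at 11 without a new compound (F0). It changes the bond-forming logic from oxidative coupling at a low-valent metal to carbophilic π-acid activation of the alkyne. A cationic monovalent gold complex such as [(t-Bu)2(o-biphenyl)P]Au(NCMe)SbF6 in CH2Cl2 at rt would be used. The C10=C1 alkene then attacks the gold-bound alkyne to form C5–C10 through a cyclopropyl gold carbene, and the pendant vinyl group closes C3–C4. This is a known formal [4+2] of unactivated dienynes, though competing cyclisation modes are possible with this substitution pattern. The same chair-like tether preference should govern C10.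

Step 13. Control of the C7 configuration may be insufficient, because kinetic attack is axial and the equatorial preference is only modest with C5 being sp2. Enolisation toward C9 and attack of base on the C3 ester during equilibration are further losses. The fallback sets out from 18 and comes back at 22. The kinetic enolate (NaN(SiMe3)2, TMEDA, THF, −78 °C) would be O-acylated with allyl chloroformate to give allyl (3S,10R)-3β-(2-methylpropanoyloxy)-11,12,13-trinoreudesma-4,7-dien-8-yl carbonate F1. A decarboxylative asymmetric Tsuji–Trost allylation would follow (Pd2(dba)3·CHCl3, the DACH-phenyl diphosphine enantiomer matched for β-face delivery, toluene, rt). It transfers the allyl group to C7 regiospecifically, under neutral conditions and under catalyst control, so no base equilibration is needed.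

Step 2. Enantioselectivity may be eroded with the unbranched aliphatic aldehyde, through a loosely organised transition state and uncatalysed background allenylboration, and it cannot be upgraded later on oily intermediates. The fallback sets out from 2 and comes back at 4. Corey–Chaykovsky methylenation (trimethylsulfonium iodide, NaH, DMSO/THF) should give racemic 2-(pent-3-yn-1-yl)oxirane F2. Hydrolytic kinetic resolution with the enantiomer of (salen)Co(OAc) that hydrolyses the (S)-epoxide (0.55 equiv water) should leave (2R)-2-(pent-3-yn-1-yl)oxirane F3 and convert the rest into (2S)-hept-5-yne-1,2-diol F4, which is removed. LiC≡CH·H2N(CH2)2NH2 in DMSO then opens F3 at the terminal carbon to give 4 with the stereocentre untouched.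

Further compounds
F0 | step 6 | none | none
F1 | step 13 | allyl (3S,10R)-3β-(2-methylpropanoyloxy)-11,12,13-trinoreudesma-4,7-dien-8-yl carbonate | C=CCOC(=O)OC1=CCC2=C(C)[C@@H](OC(=O)C(C)C)CC[C@]2(C)C1
F2 | step 2 | racemic 2-(pent-3-yn-1-yl)oxirane | CC#CCCC1CO1
F3 | step 2 | (2R)-2-(pent-3-yn-1-yl)oxirane | CC#CCC[C@@H]1CO1
F4 | step 2 | (2S)-hept-5-yne-1,2-diol | CC#CCC[C@H](O)CO
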